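**Retrosynthetic overview**
1. Endgame, ring A oxygens last: target ⇐ Lindlar reduction of a 14-yne ⇐ staged acylation of a 2α,3α-diol ⇐ α-face OsO4 on a Δ2-ene ⇐ Δ1-3-ketone (hydrazone transposition) ⇐ LiAlH4 opening of a C20(=O)–O–C3 bridged lactone.
2. Key disconnection: C3–C4 and C5–C10 together, by an intramolecular Diels–Alder reaction of a 3-alkenyl-5-bromo-2-pyrone with its own prenyl terminus. Rings A and B form in this one operation from a precursor that has no carbocycle.
3. Enabling feature: in ring A the chain C10–C1–C2–C3, the oxygen on C3 and the oxygenated carbon C20 on C10 are the six ring atoms of a 2-pyrone (C20 = lactone C=O, O-3 = ring O). C4(CH3)2=C5H is a prenyl end, and C6–C7–C8=C9 of ring B is a four-atom tether whose Z-tetrasubstituted alkene and C7 carbinol preorganise and steer the cycloaddition.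
4. Precursor assembly: C9–C10 by Stille coupling, C8=C9 by anti-carbomagnesiation/iodination of a propargylic alcohol, C7 by asymmetric transfer hydrogenation of an ynone, C7–C8 by acetylide acylation.
5. C13 comes from Sharpless epoxidation of geraniol. The vinyl group travels as a silylalkyne, so the prenyl alkene is the only dienophile and the Δ2-ene the only alkene open to OsO4.

Key step: step 13

Remark: labdane numbering is used (decalin C1–C10, gem-dimethyl on C4, C17 = CH3 on C8, C20 = CH2O on C10, side chain C11–C16; β = face of C20). TES = triethylsilyl, TBS = tert-butyldimethylsilyl. Compounds 1, 8, 17 and 28 are taken as commercial.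

**Step 1**
Reactants: 1 geraniol
Product: 2 (2R,3R)-2,3-epoxygeraniol
Conditions: Ti(OiPr)4 (5 mol %), D-(−)-diethyl tartrate (7 mol %), t-BuOOH, 4 Å MS, CH2Cl2, −20 °C
Reagents that add atoms: tert-butyl hydroperoxide, CC(C)(C)OO
Why: Sharpless asymmetric epoxidation acts only on the allylic alcohol alkene, and the D-(−)-tartrate should give the (2R,3R)-epoxide, whose C3–O bond becomes the C13–O bond of the target in the required (R) configuration.

**Step 2**
Reactants: 2 (2R,3R)-2,3-epoxygeraniol
Product: 3 (2S,3R)-epoxygeranyl chloride (1-chloro-2,3-epoxide, both epoxide carbons spatially unchanged)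
Conditions: PPh3, CCl4, NaHCO3 (buffer), reflux
Reagents that add atoms: tetrachloromethane, ClC(Cl)(Cl)Cl
Why: Appel chlorination replaces the primary hydroxyl under near-neutral conditions without touching the epoxide stereocentres.

**Step 3**
Reactants: 3 (2S,3R)-epoxygeranyl chloride
Product: 5 (R)-3,7-dimethyl-3-(triethylsilyloxy)-1-(triethylsilyl)oct-6-en-1-yne, via dilithium alkynolate 4 (not isolated)
Conditions: n-BuLi (3.3 equiv), THF, −40 °C; then TESCl (2.5 equiv), DMAP (cat.), −40 °C → rt
Reagents that add atoms: chlorotriethylsilane, CC[Si](Cl)(CC)CC; n-butyllithium, [Li]CCCC (lithium in 4 only)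
Why: Base-induced double elimination of a 2,3-epoxy chloride (epoxide opening to the chloroallylic alkoxide, then loss of HCl) gives the tertiary propargylic alkoxide with its C–O stereocentre untouched, and silylation of the dianion on O and C masks the future vinyl group as a hindered silylalkyne.

**Step 4**
Reactants: 5 bis-TES dehydrolinalool
Product: 6 (R)-4-methyl-4-(triethylsilyloxy)-6-(triethylsilyl)hex-5-ynal
Conditions: O3, CH2Cl2, −78 °C, Sudan III end point; then Me2S, −78 °C → rt
Reagents that add atoms: ozone, [O-][O+]=O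
Why: Ozonolysis with reductive work-up cleaves the electron-rich trisubstituted alkene much faster than the hindered silylalkyne and leaves the aldehyde whose carbonyl carbon is C9.

**Step 5**
Reactants: 6 aldehyde
Product: 7 (R)-1,1-dibromo-5-methyl-5-(triethylsilyloxy)-7-(triethylsilyl)hept-1-en-6-yne
Conditions: CBr4, PPh3, CH2Cl2, 0 °C
Reagents that add atoms: tetrabromomethane, BrC(Br)(Br)Br
Why: The first stage of the Corey–Fuchs homologation (dibromoolefination) adds C8 under conditions that the silyl groups tolerate.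

**Step 6**
Reactants: 8 4-methylpent-3-enoic acid
Product: 10 N-methoxy-N,4-dimethylpent-3-enamide, via acyl imidazole 9 (not isolated)
Conditions: CDI, CH2Cl2, rt; then MeNHOMe·HCl, rt
Reagents that add atoms: N,O-dimethylhydroxylamine hydrochloride, CNOC.Cl; 1,1'-carbonyldiimidazole, O=C(n1ccnc1)n1ccnc1 (imidazolyl group in 9 only)
Why: Weinreb amide formation through the acyl imidazole is mild enough to keep the β,γ-alkene (C5=C4) out of conjugation.

**Step 7**
Reactants: 7 dibromoolefin; 10 Weinreb amide
Product: 12 (R)-2,10-dimethyl-10-(triethylsilyloxy)-12-(triethylsilyl)dodec-2-ene-6,11-diyn-5-one, via lithium acetylide 11 (not isolated)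
Conditions: 7, n-BuLi (2.05 equiv), THF, −78 → −20 °C; then 10, −78 °C; AcOH quench at −78 °C
Reagents that add atoms: n-butyllithium, [Li]CCCC (lithium in 11 only)
Why: The second stage of the Corey–Fuchs sequence gives the acetylide, which acylates once on the Weinreb amide because the chelated tetrahedral adduct survives until the cold acidic quench, and that quench also prevents isomerisation of the β,γ-unsaturated ynone.

**Step 8**
Reactants: 12 ynone
Product: 13 (5R,10R)-2,10-dimethyl-10-(triethylsilyloxy)-12-(triethylsilyl)dodec-2-ene-6,11-diyn-5-ol (carbinol carbon = C7)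
Conditions: Ru(p-cymene)[(R,R)-TsDPEN] (3 mol %), i-PrOH, rt
Reagents that add atoms: none
Why: Noyori asymmetric transfer hydrogenation of ynones runs without base, distinguishes the alkynyl from the alkyl flank, and with the (R,R)-catalyst should give the (R)-carbinol that is C7 of the target.

**Step 9**
Reactants: 13 (R)-propargylic alcohol
Product: 15 (5R,6Z,10R)-7-iodo-2,6,10-trimethyl-10-(triethylsilyloxy)-12-(triethylsilyl)dodeca-2,6-dien-11-yn-5-ol, via oxamagnesacyclopentene 14 (not isolated)
Conditions: MeMgBr (4 equiv), CuI (20 mol %), Et2O–THF, 0 °C → rt; then I2, −40 → 0 °C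
Reagents that add atoms: methylmagnesium bromide, C[Mg]Br; iodine, II
Why: Copper-catalysed hydroxyl-directed anti-carbomagnesiation of a propargylic alcohol puts the methyl group on the proximal carbon C8 and magnesium on C9 inside a five-membered chelate, so iodinolysis with retention gives the tetrasubstituted iodide with iodine cis to C7.

**Step 10**
Reactants: 15 iodo alcohol
Product: 16 the C7 tert-butyldimethylsilyl ether of 15
Conditions: TBSOTf, 2,6-lutidine, CH2Cl2, −40 → 0 °C
Reagents that add atoms: tert-butyldimethylsilyl triflate, CC(C)(C)[Si](C)(C)OS(=O)(=O)C(F)(F)F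
Why: Silyl triflate/lutidine silylation protects the hindered allylic alcohol without ionising it and supplies the bulky C7 substituent that steers the key step.

**Step 11**
Reactants: 17 3,5-dibromo-2H-pyran-2-one
Product: 18 5-bromo-3-(trimethylstannyl)-2H-pyran-2-one
Conditions: (Me3Sn)2, Pd(PPh3)4 (5 mol %), toluene, 90 °C
Reagents that add atoms: hexamethylditin, C[Sn](C)(C)[Sn](C)(C)C
Why: Palladium-catalysed stannylation follows the established preference of Pd(0) for oxidative addition at the more electron-poor C3–Br bond of this pyrone.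

**Step 12**
Reactants: 16 alkenyl iodide; 18 stannylpyrone
Product: 19 5-bromo-3-[(5R,6Z,10R)-5-(TBSO)-2,6,10-trimethyl-10-(TESO)-12-(TES)dodeca-2,6-dien-11-yn-7-yl]-2H-pyran-2-one
Conditions: Pd2(dba)3 (5 mol %), AsPh3 (20 mol %), CuI (20 mol %), DMF, 45 °C
Reagents that add atoms: none
Why: Copper-assisted Stille coupling forms C9–C10 with retention of alkene geometry, because the alkenyl iodide undergoes oxidative addition ahead of the pyrone C5–Br bond.

**Step 13**
Reactants: 19 3-alkenyl-5-bromo-2-pyrone
Product: 20 2-bromo-7α-(TBSO)-13-(TESO)-15-(TES)labda-1,8-dien-14-yn-20,3β-olide (5α-H, C20 β, 13R)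
Conditions: PhMe (0.01 M), BHT (10 mol %), degassed, sealed tube, 105–110 °C
Reagents that add atoms: none
Why: This is a thermal intramolecular Diels–Alder reaction in which the s-cis-locked pyrone diene C10=C1–C2=C3 (pyrone C3–C6) adds suprafacially, in a concerted but asynchronous way, to the prenyl alkene C5=C4 and gives a 2-oxabicyclo[2.2.2]oct-5-en-3-one in which C20(=O)–O still bridges C10 and C3. The closest known reaction type is the cycloaddition of 5-halo-2-pyrones with a Me2C=CH– alkene held on a four-atom tether, which proceeds near 100 °C with the CO2 bridge kept; the bromine lowers the diene LUMO and stabilises the adduct against cycloreversion, and the Z-alkene of the tether, twisted out of the pyrone plane by its four substituents, already holds C7 over one pyrone face. Ring B closes through C5–C10 as the fused six-membered ring of a type 1 (1,3,9-decatriene) IMDA, and ring A closes through C3–C4 as the new cyclohexene, held as a boat by the lactone bridge. C10 and C3 are set together because both bonds form on the same pyrone face (C20 and O-3 necessarily cis); C5 is set by the exo placement of the tether (C6 beside the lactone carbonyl, H-5 under C1=C2), which lets the C11 methylene lean towards C1–H rather than the carbonyl oxygen and keeps the C7–O dipole away from C20=O, so that H-5 and C20 end up trans; and the absolute sense comes from C7, whose OTBS group must sit pseudoaxial in the forming half-chair to avoid A(1,2) strain with the C17 methyl. The step needs chemoselectivity (the silylalkyne and the tetrasubstituted C8=C9 alkene are too hindered to compete and no vinyl group is present), regioselectivity (fixed by the tether length, which overrides the weak polarity preference of the alkene) and a temperature below the onset of CO2 loss.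

**Step 14**
Reactants: 20 bromo adduct
Product: 21 7α-(TBSO)-13-(TESO)-15-(TES)labda-1,8-dien-14-yn-20,3β-olide
Conditions: n-Bu3SnH, AIBN (cat.), PhH, 80 °C
Reagents that add atoms: none
Why: Radical hydrodebromination with tin hydride removes the activating bromine, since the C2 vinyl radical is quenched by the stannane faster than it can do anything else and the lactone is inert.

**Step 15**
Reactants: 21 bridged lactone
Product: 22 7α-(TBSO)-13-(TESO)-15-(TES)labda-1,8-dien-14-yne-3β,20-diol
Conditions: LiAlH4, Et2O, 0 °C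
Reagents that add atoms: none
Why: Lactone reduction with LiAlH4 cuts the temporary bridge, brings C20 to the CH2OH level of the target and frees the 3β-allylic alcohol, while silyl ethers and the O-protected silylalkyne survive at 0 °C.

**Step 16**
Reactants: 22 diol
Product: 23 20-hydroxy-7α-(TBSO)-13-(TESO)-15-(TES)labda-1,8-dien-14-yn-3-one
Conditions: MnO2, CH2Cl2, rt
Reagents that add atoms: none
Why: Manganese dioxide oxidises only the allylic C3 alcohol and leaves the neopentyl primary C20 alcohol alone.

**Step 17**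
Reactants: 23 hydroxy enone
Product: 24 20-acetoxy-7α-(TBSO)-13-(TESO)-15-(TES)labda-1,8-dien-14-yn-3-one
Conditions: Ac2O, pyridine, DMAP (cat.), CH2Cl2, rt
Reagents that add atoms: acetic anhydride, CC(=O)OC(C)=O
Why: DMAP-catalysed acetylation of the only free hydroxyl installs the C20 acetate of the target before the ring A diol exists.

**Step 18**
Reactants: 24 acetoxy enone
Product: 25 the C3 p-toluenesulfonylhydrazone of 24
Conditions: TsNHNH2, PPTS (cat.), 4 Å MS, THF, 50 °C
Reagents that add atoms: p-toluenesulfonyl hydrazide, Cc1ccc(cc1)S(=O)(=O)NN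
Why: Hydrazone condensation is routine for 4,4-dimethyl-3-ketones, and conjugate addition at C1 is blocked by the neighbouring quaternary C10.

**Step 19**
Reactants: 25 tosylhydrazone
Product: 26 20-acetoxy-7α-(TBSO)-13-(TESO)-15-(TES)labda-2,8-dien-14-yne
Conditions: catecholborane, CHCl3, −10 °C → rt; then NaOAc·3H2O, reflux
Reagents that add atoms: none
Why: In the Kabalka reduction of an α,β-unsaturated tosylhydrazone (1,2-hydride addition, loss of sulfinate, retro-ene loss of N2 from the allylic diazene), hydrogen is delivered to C1 and the alkene moves regiospecifically to C2=C3, which erases the C3 oxygen that the bridge had forced onto the β face.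

**Step 20**
Reactants: 26 Δ2-ene
Product: 27 20-acetoxy-7α-(TBSO)-13-(TESO)-15-(TES)labd-8-en-14-yne-2α,3α-diol
Conditions: OsO4 (4 mol %), NMO, acetone–H2O, 0 °C → rt
Reagents that add atoms: N-methylmorpholine N-oxide, C[N+]1([O-])CCOCC1; water, O (oxygen is passed on by catalytic osmium tetroxide, O=[Os](=O)(=O)=O)
Why: Upjohn dihydroxylation attacks the cis-disubstituted Δ2-alkene from the α face, because the axial C20 group and the 4β-methyl block the β face, and so sets C2 and C3 as the cis-2α,3α-diol, while the hindered tetrasubstituted C8=C9 alkene and the silylalkyne react far more slowly.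

**Step 21**
Reactants: 27 2α,3α-diol; 28 angelic acid
Product: 30 2α-angeloyloxy-20-acetoxy-7α-(TBSO)-13-(TESO)-15-(TES)labd-8-en-14-yn-3α-ol, via mixed anhydride 29 (not isolated)
Conditions: 28, 2,4,6-Cl3C6H2COCl, Et3N, PhMe, rt; then 27, 75 °C
Reagents that add atoms: 2,4,6-trichlorobenzoyl chloride, O=C(Cl)c1c(Cl)cc(Cl)cc1Cl (aroyl group in 29 only)
Why: Yamaguchi-type mixed-anhydride esterification without a nucleophilic catalyst keeps the Z geometry of the angelate, and the equatorial 2α-OH is acylated in preference to the axial, neopentyl 3α-OH.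

**Step 22**
Reactants: 30 monoangelate
Product: 31 3α,20-diacetoxy-2α-angeloyloxy-7α-(TBSO)-13-(TESO)-15-(TES)labd-8-en-14-yne
Conditions: Ac2O, DMAP, Et3N, CH2Cl2, rt → 35 °C
Reagents that add atoms: acetic anhydride, CC(=O)OC(C)=O
Why: DMAP-catalysed acetylation forces the remaining hindered axial 3α-OH to react, and an angelate ester once formed is stable to these conditions.

**Step 23**
Reactants: 31 fully protected triester
Product: 32 3α,20-diacetoxy-2α-angeloyloxylabd-8-en-14-yne-7α,13-diol (14,15-didehydro target)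
Conditions: TBAF–AcOH (1:1), THF, 0 °C → rt
Reagents that add atoms: none
Why: Buffered fluoride desilylation removes the O-TBS, O-TES and C-TES groups in one operation, and the acetic acid keeps the medium too weakly basic for ester cleavage, acyl migration or angelate isomerisation.

**Step 24**
Reactants: 32 ethynyl carbinol
Product: 33 target, CNP0180940.1
Conditions: H2 (1 atm), Lindlar catalyst, quinoline, EtOAc, rt, stopped after 1 equiv H2
Reagents that add atoms: none
Why: Lindlar semihydrogenation of a terminal tertiary propargylic alcohol stops at the vinyl carbinol and touches neither the tetrasubstituted alkene nor the trisubstituted angelate.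

**Compound list**
1 | geraniol | CC(C)=CCC/C(C)=C/CO | starting material
2 | (2R,3R)-2,3-epoxygeraniol | OC[C@H]1O[C@]1(C)CCC=C(C)C | intermediate
3 | (2S,3R)-epoxygeranyl chloride | ClC[C@H]1O[C@]1(C)CCC=C(C)C | intermediate
4 | dilithium salt of (R)-dehydrolinalool (not isolated) | [Li+].[Li+].[C-]#C[C@](C)([O-])CCC=C(C)C | intermediate
5 | (R)-3,7-dimethyl-3-(triethylsilyloxy)-1-(triethylsilyl)oct-6-en-1-yne | CC[Si](CC)(CC)C#C[C@](C)(O[Si](CC)(CC)CC)CCC=C(C)C | intermediate
6 | (R)-4-methyl-4-(triethylsilyloxy)-6-(triethylsilyl)hex-5-ynal | CC[Si](CC)(CC)C#C[C@](C)(O[Si](CC)(CC)CC)CCC=O | intermediate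
7 | (R)-1,1-dibromo-5-methyl-5-(triethylsilyloxy)-7-(triethylsilyl)hept-1-en-6-yne | CC[Si](CC)(CC)C#C[C@](C)(O[Si](CC)(CC)CC)CCC=C(Br)Br | intermediate
8 | 4-methylpent-3-enoic acid | CC(C)=CCC(=O)O | starting material
9 | 1-(4-methylpent-3-enoyl)imidazole (not isolated) | CC(C)=CCC(=O)n1ccnc1 | intermediate
10 | N-methoxy-N,4-dimethylpent-3-enamide | CC(C)=CCC(=O)N(C)OC | intermediate
11 | lithium acetylide from 7 (not isolated) | CC[Si](CC)(CC)C#C[C@](C)(O[Si](CC)(CC)CC)CCC#C[Li] | intermediate
12 | ynone | CC[Si](CC)(CC)C#C[C@](C)(O[Si](CC)(CC)CC)CCC#CC(=O)CC=C(C)C | intermediate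
13 | (5R,10R)-propargylic alcohol | CC[Si](CC)(CC)C#C[C@](C)(O[Si](CC)(CC)CC)CCC#C[C@H](O)CC=C(C)C | intermediate
14 | oxamagnesacyclopentene (not isolated) | CC[Si](CC)(CC)C#C[C@](C)(O[Si](CC)(CC)CC)CCC1=C(C)[C@@H](CC=C(C)C)O[Mg]1 | intermediate
15 | (Z)-iodo allylic alcohol | CC[Si](CC)(CC)C#C[C@](C)(O[Si](CC)(CC)CC)CC/C(I)=C(\C)[C@H](O)CC=C(C)C | intermediate
16 | (Z)-iodide, C7 TBS ether | CC[Si](CC)(CC)C#C[C@](C)(O[Si](CC)(CC)CC)CC/C(I)=C(\C)[C@H](O[Si](C)(C)C(C)(C)C)CC=C(C)C | intermediate
17 | 3,5-dibromo-2H-pyran-2-one | O=C1OC=C(Br)C=C1Br | starting material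
18 | 5-bromo-3-(trimethylstannyl)-2H-pyran-2-one | O=C1OC=C(Br)C=C1[Sn](C)(C)C | intermediate
19 | 3-alkenyl-5-bromo-2-pyrone (cycloaddition precursor) | CC[Si](CC)(CC)C#C[C@](C)(O[Si](CC)(CC)CC)CC/C(C1=CC(Br)=COC1=O)=C(\C)[C@H](O[Si](C)(C)C(C)(C)C)CC=C(C)C | intermediate
20 | 2-bromo-labda-1,8-dien-14-yn-20,3β-olide (7α-OTBS, 13-OTES, 15-TES) | CC[Si](CC)(CC)C#C[C@](C)(O[Si](CC)(CC)CC)CCC1=C(C)[C@H](O[Si](C)(C)C(C)(C)C)C[C@H]2C(C)(C)[C@@H]3C(Br)=C[C@]12C(=O)O3 | intermediate
21 | labda-1,8-dien-14-yn-20,3β-olide (7α-OTBS, 13-OTES, 15-TES) | CC[Si](CC)(CC)C#C[C@](C)(O[Si](CC)(CC)CC)CCC1=C(C)[C@H](O[Si](C)(C)C(C)(C)C)C[C@H]2C(C)(C)[C@@H]3C=C[C@]12C(=O)O3 | intermediate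
22 | 3β,20-diol | CC[Si](CC)(CC)C#C[C@](C)(O[Si](CC)(CC)CC)CCC1=C(C)[C@H](O[Si](C)(C)C(C)(C)C)C[C@H]2C(C)(C)[C@@H](O)C=C[C@]12CO | intermediate
23 | 20-hydroxy-Δ1-3-ketone | CC[Si](CC)(CC)C#C[C@](C)(O[Si](CC)(CC)CC)CCC1=C(C)[C@H](O[Si](C)(C)C(C)(C)C)C[C@H]2C(C)(C)C(=O)C=C[C@]12CO | intermediate
24 | 20-acetoxy-Δ1-3-ketone | CC[Si](CC)(CC)C#C[C@](C)(O[Si](CC)(CC)CC)CCC1=C(C)[C@H](O[Si](C)(C)C(C)(C)C)C[C@H]2C(C)(C)C(=O)C=C[C@]12COC(C)=O | intermediate
25 | tosylhydrazone of 24 | CC[Si](CC)(CC)C#C[C@](C)(O[Si](CC)(CC)CC)CCC1=C(C)[C@H](O[Si](C)(C)C(C)(C)C)C[C@H]2C(C)(C)C(=NNS(=O)(=O)c3ccc(C)cc3)C=C[C@]12COC(C)=O | intermediate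
26 | 20-acetoxy-Δ2-ene | CC[Si](CC)(CC)C#C[C@](C)(O[Si](CC)(CC)CC)CCC1=C(C)[C@H](O[Si](C)(C)C(C)(C)C)C[C@H]2C(C)(C)C=CC[C@]12COC(C)=O | intermediate
27 | 20-acetoxy-2α,3α-diol | CC[Si](CC)(CC)C#C[C@](C)(O[Si](CC)(CC)CC)CCC1=C(C)[C@H](O[Si](C)(C)C(C)(C)C)C[C@H]2C(C)(C)[C@H](O)[C@H](O)C[C@]12COC(C)=O | intermediate
28 | angelic acid, (Z)-2-methylbut-2-enoic acid | C/C=C(/C)C(=O)O | starting material
29 | angelic 2,4,6-trichlorobenzoic anhydride (not isolated) | C/C=C(/C)C(=O)OC(=O)c1c(Cl)cc(Cl)cc1Cl | intermediate
30 | 2α-angelate 3α-ol 20-acetate | CC[Si](CC)(CC)C#C[C@](C)(O[Si](CC)(CC)CC)CCC1=C(C)[C@H](O[Si](C)(C)C(C)(C)C)C[C@H]2C(C)(C)[C@H](O)[C@H](OC(=O)/C(C)=C\C)C[C@]12COC(C)=O | intermediate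
31 | 2α-angelate 3α,20-diacetate, fully silylated | CC[Si](CC)(CC)C#C[C@](C)(O[Si](CC)(CC)CC)CCC1=C(C)[C@H](O[Si](C)(C)C(C)(C)C)C[C@H]2C(C)(C)[C@H](OC(C)=O)[C@H](OC(=O)/C(C)=C\C)C[C@]12COC(C)=O | intermediate
32 | 14,15-didehydro target (ethynyl carbinol) | C#C[C@](C)(O)CCC1=C(C)[C@H](O)C[C@H]2C(C)(C)[C@H](OC(C)=O)[C@H](OC(=O)/C(C)=C\C)C[C@]12COC(C)=O | intermediate
33 | CNP0180940.1 | C=C[C@](C)(O)CCC1=C(C)[C@H](O)C[C@H]2C(C)(C)[C@H](OC(C)=O)[C@H](OC(=O)/C(C)=C\C)C[C@]12COC(C)=O | target

**Step count**
Total step count: 24. Longest linear sequence: 22 (steps 1–5, 7–10, 12–24).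

**Steps most likely to fail**

**1. Step 13 (intramolecular pyrone Diels–Alder).**
- What may go wrong: bond formation at the fully substituted alkene carbon C4 may be slow, since C4 is sterically loaded and the tether imposes a bond polarity that runs against the weak intrinsic preference of the alkene. At the temperature then needed, loss of CO2 from the adduct or poor exo/endo discrimination could take over.
- Fallback: it sets out from 19, comes back at 23, and no longer makes the quaternary C4 in the cycloaddition. Ethenolysis of 19 (Hoveyda–Grubbs II catalyst, ethylene, CH2Cl2) trims the prenyl end to give the allyl analogue F1. In F1 the nucleophilic terminal CH2 meets pyrone C6 in the matched, unhindered sense, so the same cycloaddition should run at lower temperature to the 4,4-bisnor bromo adduct F2.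
- Tin hydride debromination then gives the bisnor lactone F3, LiAlH4 the bisnor diol F4, and MnO2 the bisnor hydroxy enone F5.
- The gem-dimethyl group is added by two successive kinetic α′-methylations (LDA, 2.2 equiv, then MeI, THF–DMPU). C4 is the only enolisable position and the lithium alkoxide of C20–OH stays unalkylated. This passes through the 4α-methyl enone F6 and ends at 23.

**2. Step 9 (anti-carbomagnesiation of the secondary propargylic alcohol).**
- What may go wrong: the magnesium alkoxide of a branched carbinol may add MeMgBr too slowly, so that unreacted alkyne is returned or regiocontrol erodes.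
- Fallback: it sets out from 7, comes back at 15, moves the carbometalation to the unbranched substrate class on which it is best established, and creates C7 afterwards by reagent control.
- The acetylide 11, generated from 7 as in step 7, is trapped with paraformaldehyde to give the primary propargylic alcohol F7. MeMgBr/CuI gives the unsubstituted oxamagnesacyclopentene F8, and iodinolysis gives the (Z)-iodo allylic alcohol F9.
- MnO2 gives the (Z)-β-iodo enal F10. Brown allylboration with the B-allyldiisopinocampheylborane derived from (−)-α-pinene, followed by oxidative work-up, sets C7 in the homoallylic alcohol F11. Cross metathesis with 2-methyl-2-butene (Grubbs II) then turns the terminal vinyl group into the prenyl terminus of 15.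

**3. Step 12 (Stille coupling of the tetrasubstituted iodide).**
- What may go wrong: oxidative addition and transmetalation at the crowded alkenyl iodide may be slower than self-coupling of the bromostannane.
- Fallback: it reverses the polarity, sets out from 16 and 17, comes back at 19, and makes step 11 unnecessary.
- Iodine–lithium exchange on 16 (t-BuLi, 2 equiv, Et2O, −78 °C) gives the configurationally stable alkenyllithium F12. ZnBr2 converts it into the alkenylzinc bromide F13. Negishi coupling with 17 itself (Pd(PPh3)4, THF, rt) uses the preference of Pd(0) for the C3–Br bond to give 19.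

**Further compounds**
F1 | step 13 | allyl analogue of 19 | CC[Si](CC)(CC)C#C[C@](C)(O[Si](CC)(CC)CC)CC/C(C1=CC(Br)=COC1=O)=C(\C)[C@H](O[Si](C)(C)C(C)(C)C)CC=C
F2 | step 13 | 4,4-bisnor bromo adduct | CC[Si](CC)(CC)C#C[C@](C)(O[Si](CC)(CC)CC)CCC1=C(C)[C@H](O[Si](C)(C)C(C)(C)C)C[C@H]2C[C@@H]3C(Br)=C[C@]12C(=O)O3
F3 | step 13 | bisnor lactone | CC[Si](CC)(CC)C#C[C@](C)(O[Si](CC)(CC)CC)CCC1=C(C)[C@H](O[Si](C)(C)C(C)(C)C)C[C@H]2C[C@@H]3C=C[C@]12C(=O)O3
F4 | step 13 | bisnor diol | CC[Si](CC)(CC)C#C[C@](C)(O[Si](CC)(CC)CC)CCC1=C(C)[C@H](O[Si](C)(C)C(C)(C)C)C[C@H]2C[C@@H](O)C=C[C@]12CO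
F5 | step 13 | bisnor hydroxy enone | CC[Si](CC)(CC)C#C[C@](C)(O[Si](CC)(CC)CC)CCC1=C(C)[C@H](O[Si](C)(C)C(C)(C)C)C[C@H]2CC(=O)C=C[C@]12CO
F6 | step 13 | 4α-methyl enone | CC[Si](CC)(CC)C#C[C@](C)(O[Si](CC)(CC)CC)CCC1=C(C)[C@H](O[Si](C)(C)C(C)(C)C)C[C@H]2[C@H](C)C(=O)C=C[C@]12CO
F7 | step 9 | primary propargylic alcohol | CC[Si](CC)(CC)C#C[C@](C)(O[Si](CC)(CC)CC)CCC#CCO
F8 | step 9 | unsubstituted oxamagnesacyclopentene | CC[Si](CC)(CC)C#C[C@](C)(O[Si](CC)(CC)CC)CCC1=C(C)CO[Mg]1
F9 | step 9 | (Z)-iodo allylic alcohol | CC[Si](CC)(CC)C#C[C@](C)(O[Si](CC)(CC)CC)CC/C(I)=C(\C)CO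
F10 | step 9 | (Z)-β-iodo enal | CC[Si](CC)(CC)C#C[C@](C)(O[Si](CC)(CC)CC)CC/C(I)=C(\C)C=O
F11 | step 9 | homoallylic alcohol | CC[Si](CC)(CC)C#C[C@](C)(O[Si](CC)(CC)CC)CC/C(I)=C(\C)[C@H](O)CC=C
F12 | step 12 | alkenyllithium | CC[Si](CC)(CC)C#C[C@](C)(O[Si](CC)(CC)CC)CC/C([Li])=C(\C)[C@H](O[Si](C)(C)C(C)(C)C)CC=C(C)C
F13 | step 12 | alkenylzinc bromide | CC[Si](CC)(CC)C#C[C@](C)(O[Si](CC)(CC)CC)CC/C([Zn]Br)=C(\C)[C@H](O[Si](C)(C)C(C)(C)C)CC=C(C)C
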